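Over 43 min at one constant temperature, four flasks have been followed through their starting material, and a fifth, the south-east run, is asked about.

| flask | starting material | coupling partner | free catalyst | time |
|---|---|---|---|---|
| west | 250 mM | 275 mM | 7.50 mM |  |
| south-west | 250 mM | 830 mM | 7.50 mM |  |
| north | 500 mM | 275 mM | 7.50 mM |  |
| east | 250 mM | 275 mM | 15.0 mM |  |
| south-east | 500 mM | 830 mM | 7.50 mM | 43 min |

- west run (time / min: [starting material] / mM): 1.9: 215.5; 5.8: 157.9; 11: 102.5; 18: 57.2; 25: 30.4; 34: 13.9; 43: 5.3
- south-west run (time / min: [starting material] / mM): 1.9: 222.4; 5.8: 177.0; 11: 128.9; 18: 84.8; 25: 54.3; 34: 31.5; 43: 17.7
- north run (time / min: [starting material] / mM): 1.9: 434.1; 5.8: 317.4; 11: 203.4; 18: 108.2; 25: 56.4; 34: 21.3; 43: 7.9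
- east run (time / min: [starting material] / mM): 1.9: 201.1; 5.8: 123.6; 11: 62.2; 18: 21.4; 25: 7.4; 34: 1.8; 43: 0

(standard deviation of a reading: 0.8 mM)

- Overall: starting material + coupling partner -> product, with free catalyst as catalyst.
- Constant volume, constant temperature.
- A reading of a species includes what of it is bound.
- "The second partner" is coupling partner.
- An order is taken over about fifteen percent of the charge, up and down.

1. order of the initial rate in [coupling partner], near the charge of the west run, the rate being that where two percent of its starting material are product
2. order of the initial rate in [starting material], near the charge of the west run, the rate being that where two percent of its starting material are product (one fixed amount of product, the same in the runs compared)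
3. starting material in the south-east run at 43 min, as a share of the starting material charged

I work with the fraction left and turn it into a constant: the logarithm of charge over reading at 5.8 min, divided by that time. This gives 0.0792 min⁻¹ for the west run, 0.121 min⁻¹ for east, 0.0595 min⁻¹ for south-west and 0.0784 min⁻¹ for north.

By 43 min the north run has lost 492 mM of starting material, more than its 275 mM of coupling partner, so starting material has a second way out that uses no partner. Two rates therefore share each constant. I assume that the catalysed one grows in proportion to the free catalyst, so going from west to east adds 0.0422 min⁻¹, the catalysed constant of the west run. That leaves 0.0370 min⁻¹ as the background constant, the first-order side loss of starting material that owes nothing to the catalyst.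

The orders asked concern product, so I subtract the background first. South-west against west then gives −0.568 in coupling partner, an average across that span and not the slope at the west charge. North against west gives 0.970 in starting material. The north and west constants stand close together despite the doubled charge, so I expect the south-east run to leave the south-west fraction, 7.08%. Background by itself would leave 20.4% over that time.

The forecast differs from me on the partner and on the last figure: −0.2, 0.91 and 5.3%, reading that “coupling partner inhibits mildly”.

The flask gives −0.45, 0.98 and 6.95%.

    free catalyst + starting material → loaded catalyst + by-product (10.56 L mol⁻¹ min⁻¹)
    loaded catalyst + coupling partner → product + free catalyst (76.20 L mol⁻¹ min⁻¹)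
    free catalyst + coupling partner ⇌ idle catalyst-reagent complex, settled at all times (4.070 L mol⁻¹)
    starting material → decomposed substrate (0.04206 min⁻¹)

The south-east run ends at 6.95% with the step from starting material to decomposed substrate, and at 40.1% without it. Multiplying that 40.1% by 20.4%, the survival I reckoned from the background constant read off the runs, gives an estimate of 8.18%. The same constant serves the south-west run, whose raw constant stands at 0.751 of the west one. With background removed from both, the ratio becomes 0.533, and the rates of product formation, 4.2 mM min⁻¹ against 8.6 mM min⁻¹, stand at 0.494.

(The data are simulated from invented constants; the scatter is artificial.)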